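The pentamer is cut at its two outer methylene links, made last by Mannich-type capping with butyrylfilicinic acid (rings A and E), and inside rings B and D. Each of these two rings is read as a 2-substituted malonyl unit (the ring carbon attached to the CH2 link to ring C together with its two hydroxyl-bearing neighbours) joined to heptane-2,4-dione (the remaining three ring carbons and the butanoyl side chain). The key step builds both arenes in one operation: each malonyl dichloride arm of a tribenzyl-protected ring C tetra(acid chloride) is C-acylated twice by its own molecule of 2,4-bis(trimethylsilyloxy)hepta-1,3-diene (two diene molecules in all), forming four C–C bonds and the B–C–D trimer.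

Key step: step 8

Remark: rings are lettered A to E along the chain (A and E are the filicinic end rings, C is the central ring); all enolised units are drawn in one tautomeric form, and the target has no stereocentre.
Remark: the diene is made through the dianion of the diketone, because this fixes the deprotonated terminus as the methyl group, which a second silylation of the mono(silyl enol ether) would not guarantee.

Step 1
Reactants: 1 1-(2,4,6-trihydroxyphenyl)butan-1-one
Product: 3 5-butanoyl-2,4,6-trihydroxybenzene-1,3-dicarbaldehyde, via bis(iminium) dichloride 2 (not isolated)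
Conditions: POCl3 (4 equiv), DMF (6 equiv), EtOAc, 0 → 25 °C; then H2O, 50 °C
Reagents that add atoms: N,N-dimethylformamide CN(C)C=O; water O
Why: Twofold Vilsmeier–Haack formylation: each of the two free ring carbons lies between two hydroxyl groups and attacks the chloroiminium ion despite the one acyl group, and water then hydrolyses the bis(iminium) salt 2 to the dialdehyde.

Step 2
Reactants: 3 5-butanoyl-2,4,6-trihydroxybenzene-1,3-dicarbaldehyde
Product: 4 2,4,6-tris(benzyloxy)-5-butanoylbenzene-1,3-dicarbaldehyde
Conditions: BnBr (4.5 equiv), K2CO3 (6 equiv), n-Bu4NI (0.1 equiv), DMF, 60 °C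
Reagents that add atoms: benzyl bromide BrCc1ccccc1
Why: Williamson ether synthesis on the three phenoxides; every ring carbon is substituted, so C-benzylation would require dearomatisation at a quaternary centre and is disfavoured, and excess bromide with iodide catalysis should carry the chelated, acidic hydroxyl groups through to the tri-ether.

Step 3
Reactants: 4 2,4,6-tris(benzyloxy)-5-butanoylbenzene-1,3-dicarbaldehyde; 5 dimethyl propanedioate
Product: 6 tetramethyl 2,2'-{[2,4,6-tris(benzyloxy)-5-butanoyl-1,3-phenylene]dimethanylylidene}dipropanedioate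
Conditions: 5 (2.5 equiv), piperidine (0.2 equiv), AcOH (0.2 equiv), toluene, reflux, Dean–Stark trap
Reagents that add atoms: none
Why: Twofold Knoevenagel condensation at the two aldehydes only, since the butanoyl ketone between two benzyloxy groups is far less electrophilic and no free ortho-hydroxyl group is left that could lactonise to a coumarin.

Step 4
Reactants: 6 tetramethyl 2,2'-{[2,4,6-tris(benzyloxy)-5-butanoyl-1,3-phenylene]dimethanylylidene}dipropanedioate
Product: 7 tetramethyl 2,2'-{[2,4,6-tris(benzyloxy)-5-butanoyl-1,3-phenylene]bis(methylene)}dipropanedioate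
Conditions: NaBH4 (1.2 equiv), THF–MeOH, 0 °C; then aq. NH4Cl
Reagents that add atoms: none
Why: Conjugate (1,4) hydride reduction of the doubly activated arylidene malonates, which is fast at 0 °C, while the ketone, twisted out of plane between two benzyloxy groups, and the esters react much more slowly with NaBH4.

Step 5
Reactants: 7 tetramethyl 2,2'-{[2,4,6-tris(benzyloxy)-5-butanoyl-1,3-phenylene]bis(methylene)}dipropanedioate
Product: 8 2,2'-{[2,4,6-tris(benzyloxy)-5-butanoyl-1,3-phenylene]bis(methylene)}dipropanedioic acid
Conditions: LiOH (12 equiv), THF–MeOH–H2O, 40 °C; then 1 M HCl, 0 °C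
Reagents that add atoms: lithium hydroxide [Li+].[OH-]
Why: Ester saponification with hydroxide, to which benzyl ethers and the hindered ketone are inert; the 2-substituted malonic acids are set free cold so that they do not decarboxylate.

Step 6
Reactants: 8 2,2'-{[2,4,6-tris(benzyloxy)-5-butanoyl-1,3-phenylene]bis(methylene)}dipropanedioic acid
Product: 9 2,2'-{[2,4,6-tris(benzyloxy)-5-butanoyl-1,3-phenylene]bis(methylene)}dipropanedioyl tetrachloride
Conditions: (COCl)2 (8 equiv), DMF (0.05 equiv), CH2Cl2, 0 → 20 °C; evaporation, used crude
Reagents that add atoms: oxalyl chloride O=C(Cl)C(Cl)=O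
Why: Acid chloride formation with oxalyl chloride under chloroiminium (Vilsmeier-type) catalysis gives only gaseous by-products, so the moisture-sensitive tetra(acid chloride), a 2-substituted malonyl dichloride of a stable class, should be obtained by evaporation and used at once.

Step 7
Reactants: 10 heptane-2,4-dione
Product: 12 (3Z)-2,4-bis(trimethylsilyloxy)hepta-1,3-diene, via dilithium dienediolate 11 (not isolated)
Conditions: LiN(iPr)2 (2.2 equiv), THF, −78 → 0 °C; then Me3SiCl (2.6 equiv), −78 → 20 °C; distillation
Reagents that add atoms: chlorotrimethylsilane C[Si](C)(C)Cl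
Why: Dianion formation followed by enolate O-silylation: after the first deprotonation at the central carbon, LiN(iPr)2 should remove the second proton from the methyl group and not from the propyl methylene (the less substituted terminus, where β-diketone dianions form), and any silicon that goes to the terminal carbon sits at the same terminus and should reach oxygen by the 1,3 carbon-to-oxygen silyl shift (Brook-type) of β-ketosilanes on distillation.

Step 8
Reactants: 9 2,2'-{[2,4,6-tris(benzyloxy)-5-butanoyl-1,3-phenylene]bis(methylene)}dipropanedioyl tetrachloride; 12 (3Z)-2,4-bis(trimethylsilyloxy)hepta-1,3-diene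
Product: 14 1-[2,4,6-tris(benzyloxy)-3,5-bis(3-butanoyl-2,4,6-trihydroxybenzyl)phenyl]butan-1-one, via open-chain silyl enol ether 13 (not isolated)
Conditions: 12 (2.4 equiv), Me3SiOTf (0.5 equiv), CH2Cl2 (0.01 M), −78 → 20 °C, slow addition of the diene; then 1 M HCl
Reagents that add atoms: none
Why: Proposed new method: two molecules of 12 are consumed for each molecule of 9 (one per malonyl dichloride arm, four molecules of Me3SiCl being released), and in each arm Me3SiOTf activates an acid chloride, the terminal CH2 carbon of the diene, its most nucleophilic site, acylates it with loss of Me3SiCl to give 13, and the remaining β-silyloxy enone is then acylated at its central carbon by the second acid chloride of the same malonyl unit, after which loss of a second Me3SiCl and enolisation of the cyclohexane-1,3,5-trione give the arene, the propyl ketone of the diene ending up as the butanoyl group. The closest known reaction types are the Lewis-acid-mediated formal [3+3] cyclisation of 1,3-bis(silyl enol ethers) with 1,3-dielectrophiles to phenols and the C-acylation of such dienes by malonyl dichloride; what is untested is the twofold use on a 2-substituted malonyl dichloride with a diketone-derived diene. Rings B and D are each closed by a 6-exo-trig C-acylation in which the enol ether carbon (enol-exo) attacks the acyl chloride carbon. No stereocentre results, because the two CH(COCl) centres of 13 disappear on aromatisation. Ring closure has to go through carbon and not through the enol oxygen, which the softer carbon terminus of the silyl enol ether, the Lewis acid and the low temperature should favour, and an arm that closed through oxygen to a 4-hydroxy-2-pyrone could still be converted to the same arene by Mg(OMe)2 in MeOH (ring opening and Claisen condensation). The second acylation must also be intramolecular, which high dilution and the six-membered transition state should secure, and ring C must stay inert, which its three benzyl ethers and the lack of a free ring carbon ensure.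

Step 9
Reactants: 14 1-[2,4,6-tris(benzyloxy)-3,5-bis(3-butanoyl-2,4,6-trihydroxybenzyl)phenyl]butan-1-one
Product: 15 1-[3,5-bis(3-butanoyl-2,4,6-trihydroxybenzyl)-2,4,6-trihydroxyphenyl]butan-1-one
Conditions: H2 (1 atm), Pd/C (10 wt% palladium on carbon), EtOAc–MeOH, 20 °C
Reagents that add atoms: none
Why: Hydrogenolysis of the three aryl benzyl ethers on zerovalent palladium; the hydrogen-bonded aryl ketones, the arene rings and the diarylmethane links should not be reduced under neutral conditions at ambient pressure.

Step 10
Reactants: 1 1-(2,4,6-trihydroxyphenyl)butan-1-one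
Product: 16 2-butanoyl-3,5-dihydroxy-6,6-dimethylcyclohexa-2,4-dien-1-one (butyrylfilicinic acid)
Conditions: NaOMe (3.2 equiv), MeI (2.4 equiv), MeOH, 0 → 20 °C; then 1 M HCl
Reagents that add atoms: iodomethane CI
Why: Base-mediated C-methylation of the acylphloroglucinol (dearomatising gem-dimethylation): the ring carbon that has taken one methyl group is the most nucleophilic site of the resulting phenoxide and takes the second one as well, a classical route to acylfilicinic acids in which under- and over-methylated by-products are removed by chromatography.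

Step 11
Reactants: 16 2-butanoyl-3,5-dihydroxy-6,6-dimethylcyclohexa-2,4-dien-1-one
Product: 17 2-butanoyl-4-[(dimethylamino)methyl]-3,5-dihydroxy-6,6-dimethylcyclohexa-2,4-dien-1-one
Conditions: CH2(NMe2)2 (1.2 equiv), CH2Cl2, 0 → 20 °C
Reagents that add atoms: N,N,N',N'-tetramethylmethanediamine CN(C)CN(C)C
Why: Mannich reaction: the acidic enol protonates the aminal to the methyleneiminium ion, which is attacked by the only unsubstituted ring carbon, the one between the two enolic C–OH carbons, and the absence of free formaldehyde limits formation of the methylene-bridged homodimer.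

Step 12
Reactants: 15 1-[3,5-bis(3-butanoyl-2,4,6-trihydroxybenzyl)-2,4,6-trihydroxyphenyl]butan-1-one; 17 2-butanoyl-4-[(dimethylamino)methyl]-3,5-dihydroxy-6,6-dimethylcyclohexa-2,4-dien-1-one
Product: 19 pentaalbaspidin BBBBB, via filicinic enone methide 18 (not isolated)
Conditions: 17 (2.4 equiv), 1,4-dioxane, 90 °C, N2 stream; then 1 M HCl
Reagents that add atoms: none
Why: Mannich-base alkylation: on heating, 17 loses dimethylamine, which is swept out, to give enone methide 18, and Michael addition of the single free, doubly hydroxyl-flanked ring carbon of each outer ring of 15 (rings B and D; ring C is fully substituted) should form the two remaining methylene links, as known for phenolic and 1,3-dione Mannich bases.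

Compound list
1 | 1-(2,4,6-trihydroxyphenyl)butan-1-one (butyrylphloroglucinol) | CCCC(=O)c1c(O)cc(O)cc1O | starting material
2 | (5-butanoyl-2,4,6-trihydroxy-1,3-phenylene)bis(N,N-dimethylmethaniminium) dichloride | CCCC(=O)c1c(O)c(C=[N+](C)C)c(O)c(C=[N+](C)C)c1O.[Cl-].[Cl-] | intermediate (not isolated)
3 | 5-butanoyl-2,4,6-trihydroxybenzene-1,3-dicarbaldehyde | CCCC(=O)c1c(O)c(C=O)c(O)c(C=O)c1O | intermediate
4 | 2,4,6-tris(benzyloxy)-5-butanoylbenzene-1,3-dicarbaldehyde | CCCC(=O)c1c(OCc2ccccc2)c(C=O)c(OCc2ccccc2)c(C=O)c1OCc1ccccc1 | intermediate
5 | dimethyl propanedioate | COC(=O)CC(=O)OC | starting material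
6 | tetramethyl 2,2'-{[2,4,6-tris(benzyloxy)-5-butanoyl-1,3-phenylene]dimethanylylidene}dipropanedioate | CCCC(=O)c1c(OCc2ccccc2)c(C=C(C(=O)OC)C(=O)OC)c(OCc2ccccc2)c(C=C(C(=O)OC)C(=O)OC)c1OCc1ccccc1 | intermediate
7 | tetramethyl 2,2'-{[2,4,6-tris(benzyloxy)-5-butanoyl-1,3-phenylene]bis(methylene)}dipropanedioate | CCCC(=O)c1c(OCc2ccccc2)c(CC(C(=O)OC)C(=O)OC)c(OCc2ccccc2)c(CC(C(=O)OC)C(=O)OC)c1OCc1ccccc1 | intermediate
8 | 2,2'-{[2,4,6-tris(benzyloxy)-5-butanoyl-1,3-phenylene]bis(methylene)}dipropanedioic acid | CCCC(=O)c1c(OCc2ccccc2)c(CC(C(=O)O)C(=O)O)c(OCc2ccccc2)c(CC(C(=O)O)C(=O)O)c1OCc1ccccc1 | intermediate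
9 | 2,2'-{[2,4,6-tris(benzyloxy)-5-butanoyl-1,3-phenylene]bis(methylene)}dipropanedioyl tetrachloride (ring C bis(malonyl dichloride)) | CCCC(=O)c1c(OCc2ccccc2)c(CC(C(Cl)=O)C(Cl)=O)c(OCc2ccccc2)c(CC(C(Cl)=O)C(Cl)=O)c1OCc1ccccc1 | intermediate
10 | heptane-2,4-dione | CCCC(=O)CC(C)=O | starting material
11 | dilithium (3Z)-hepta-1,3-diene-2,4-diolate | C=C(O[Li])/C=C(\O[Li])CCC | intermediate (not isolated)
12 | (3Z)-2,4-bis(trimethylsilyloxy)hepta-1,3-diene | C=C(O[Si](C)(C)C)/C=C(\O[Si](C)(C)C)CCC | intermediate
13 | open-chain adduct after the first C-acylation, each arm being ArCH2–CH(COCl)–CO–CH2–CO–CH=C(OSiMe3)–propyl with a Z enol ether; mixture of diastereomers at the two CH(COCl) carbons, which are lost on aromatisation | CCCC(=O)c1c(OCc2ccccc2)c(CC(C(Cl)=O)C(=O)CC(=O)/C=C(\O[Si](C)(C)C)CCC)c(OCc2ccccc2)c(CC(C(Cl)=O)C(=O)CC(=O)/C=C(\O[Si](C)(C)C)CCC)c1OCc1ccccc1 | intermediate (not isolated)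
14 | 1-[2,4,6-tris(benzyloxy)-3,5-bis(3-butanoyl-2,4,6-trihydroxybenzyl)phenyl]butan-1-one (B–C–D trimer, ring C as tribenzyl ether) | CCCC(=O)c1c(OCc2ccccc2)c(Cc2c(O)cc(O)c(C(=O)CCC)c2O)c(OCc2ccccc2)c(Cc2c(O)cc(O)c(C(=O)CCC)c2O)c1OCc1ccccc1 | intermediate
15 | 1-[3,5-bis(3-butanoyl-2,4,6-trihydroxybenzyl)-2,4,6-trihydroxyphenyl]butan-1-one (free B–C–D trimer) | CCCC(=O)c1c(O)c(Cc2c(O)cc(O)c(C(=O)CCC)c2O)c(O)c(Cc2c(O)cc(O)c(C(=O)CCC)c2O)c1O | intermediate
16 | 2-butanoyl-3,5-dihydroxy-6,6-dimethylcyclohexa-2,4-dien-1-one (butyrylfilicinic acid) | CCCC(=O)C1=C(O)C=C(O)C(C)(C)C1=O | intermediate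
17 | 2-butanoyl-4-[(dimethylamino)methyl]-3,5-dihydroxy-6,6-dimethylcyclohexa-2,4-dien-1-one | CCCC(=O)C1=C(O)C(CN(C)C)=C(O)C(C)(C)C1=O | intermediate
18 | 2-butanoyl-3-hydroxy-6,6-dimethyl-4-methylidenecyclohex-2-ene-1,5-dione | CCCC(=O)C1=C(O)C(=C)C(=O)C(C)(C)C1=O | intermediate (not isolated)
19 | pentaalbaspidin BBBBB | CCCC(=O)C1=C(O)C(Cc2c(O)c(Cc3c(O)c(Cc4c(O)c(CC5=C(O)C(C)(C)C(=O)C(C(=O)CCC)=C5O)c(O)c(C(=O)CCC)c4O)c(O)c(C(=O)CCC)c3O)c(O)c(C(=O)CCC)c2O)=C(O)C(C)(C)C1=O | target

Total step count: 12
Longest linear sequence: 9 steps (steps 1 to 6, 8, 9 and 12, from compound 1)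

Steps most likely to fail

1. Step 8 (key step, untested reaction type). An arm may close through oxygen instead of carbon, the second acylation may go intermolecularly and link molecules into oligomers, or a benzyl ether oxygen may attack its neighbouring acid chloride with loss of the benzyl group. The fallback uses known chemistry (Mannich reaction, then ortho-quinone methide alkylation of a phloroglucinol); it sets out from 1 and comes back to the route at 15. Twofold aminomethylation of 1 with bis(dimethylamino)methane in CH2Cl2 should give 1-{3,5-bis[(dimethylamino)methyl]-2,4,6-trihydroxyphenyl}butan-1-one F1, which has no free ring carbon left. Heated with a large excess of 1 (about 10 equiv) in 1,4-dioxane at 90 °C, F1 should lose dimethylamine twice, and each ortho-quinone methide is trapped by a free ring carbon of 1 to give 15 directly. The excess of 1 suppresses higher oligomers and is recovered. Rings B and D are then brought in ready-made, and steps 1 to 9 are not needed.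

2. Step 12. The second capping may stay incomplete, the enone methide may condense with itself, and the amine may promote retro-Michael exchange of methylene links, which scrambles the ring sequence. The fallback reverses the roles of the partners; it sets out from 15 and comes back at 19. Aminomethylation of the two free carbons of rings B and D of 15 with bis(dimethylamino)methane should give 1-[3,5-bis({3-butanoyl-5-[(dimethylamino)methyl]-2,4,6-trihydroxyphenyl}methyl)-2,4,6-trihydroxyphenyl]butan-1-one F2. Heating F2 with an excess of 16 (about 6 equiv) in dioxane containing acetic acid generates the quinone methides on rings B and D, where no free ring carbon remains for self-coupling, and the small, soluble carbon acid 16 traps them to give 19. Unreacted 16 is removed by chromatography.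

3. Step 6. Hydrogen chloride and the chloroiminium catalyst may promote acyl transfer to a neighbouring benzyl ether oxygen with loss of benzyl chloride (lactone formation), or dehydrochlorination to ketenes that dimerise. The fallback makes the acid chloride without hydrogen chloride; it sets out from 8 and comes back at 9. The four acid groups are silylated with hexamethyldisilazane to give tetrakis(trimethylsilyl) 2,2'-{[2,4,6-tris(benzyloxy)-5-butanoyl-1,3-phenylene]bis(methylene)}dipropanedioate F3. Treated with oxalyl chloride and catalytic DMF in CH2Cl2 at 0 °C, F3 should give 9 with Me3SiCl, CO and CO2 as the only by-products.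

Further compounds
F1 | step 8 | 1-{3,5-bis[(dimethylamino)methyl]-2,4,6-trihydroxyphenyl}butan-1-one | CCCC(=O)c1c(O)c(CN(C)C)c(O)c(CN(C)C)c1O
F2 | step 12 | 1-[3,5-bis({3-butanoyl-5-[(dimethylamino)methyl]-2,4,6-trihydroxyphenyl}methyl)-2,4,6-trihydroxyphenyl]butan-1-one | CCCC(=O)c1c(O)c(Cc2c(O)c(CN(C)C)c(O)c(C(=O)CCC)c2O)c(O)c(Cc2c(O)c(CN(C)C)c(O)c(C(=O)CCC)c2O)c1O
F3 | step 6 | tetrakis(trimethylsilyl) 2,2'-{[2,4,6-tris(benzyloxy)-5-butanoyl-1,3-phenylene]bis(methylene)}dipropanedioate | CCCC(=O)c1c(OCc2ccccc2)c(CC(C(=O)O[Si](C)(C)C)C(=O)O[Si](C)(C)C)c(OCc2ccccc2)c(CC(C(=O)O[Si](C)(C)C)C(=O)O[Si](C)(C)C)c1OCc1ccccc1
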